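**A direct plan and its weak points**

A direct plan would treat the furan as the seam. An o-iodophenol A1 and a silyl-capped arylalkyne A2 would be joined by Sonogashira coupling and 5-endo-dig heteroannulation to the 2-arylbenzofuran A3.
C3 of A3 would then be formylated to A4, and three benzyl ethers would be removed at the very end.
- **Decoration of bare arenes** (ortho-bromination/Cu-methoxylation on one ring, ortho-formylation/Dakin oxidation on the other). About ten steps would only recreate guaiacyl and 5-hydroxyguaiacyl patterns that cheap commercial phenols already carry.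
- **Vilsmeier–Haack formylation of A3.** One carbon would be added to the most advanced intermediate, with the site left to the innate reactivity of three electron-rich rings in hot POCl3/DMF.
- **Closing triple debenzylation of A4 with a large excess of BCl3.** Two aryl methyl ethers (one beside the emerging catechol), an aldehyde and an air-sensitive catechol would face a strong Lewis acid for as long as the slow primary alkyl benzyl ether needs.

**Plan of the new route**

- **Cuts:** the furan bond C2–C3 is cut by a retro-1,2-aroyl shift that re-inserts the formyl carbon between C2 and C3, turning the benzofuran into the flavylium (2-arylchromenylium) salt 7. Salt 7 is cut at its C3–C4 bond (the C3–CHO bond of the target) and at O1–C2 into salicylaldehyde 2 and acetophenone 5.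
- **Enabling feature:** O1, C2, C3, the formyl carbon and C3a of the target are the atoms O1, C2, C4, C3 and C4a of a benzopyrylium ring, one oxygen richer. O1 stands ortho to the carbon that bears C3, and the 4′-OH stands para to C2, so groups the target keeps activate both the migration terminus and the migrating carbon.
- **Ring order:** both benzene rings are bought. The six-membered pyrylium ring is made first, in the fragment union, and the furan arises last by oxidative contraction of that ring.
- **Why the weak steps vanish:** the oxygen patterns are bought, and only one OH is added, on a cheap ketone. The formyl carbon is the acetyl CH3 of 5 and is in place before any core exists. No protecting group is used, so nothing has to be stripped.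

Key step: step 5

Assumption: the target SMILES holds no stereocentre and no stereogenic double bond, so the molecule is achiral and no configuration has to be set. Compounds 1 and 3 are catalogue compounds.

**Route**

Step 1
Reactants: 1 dihydroconiferyl alcohol [4-(3-hydroxypropyl)-2-methoxyphenol]
Product: 2 2-hydroxy-5-(3-hydroxypropyl)-3-methoxybenzaldehyde
Conditions: MgCl2 (3 equiv), Et3N (6 equiv), (CH2O)n (8 equiv), MeCN, reflux; 1 M HCl work-up
Reagents that add atoms: paraformaldehyde (as formaldehyde), C=O
Why: Casnati–Skattebøl ortho-formylation, in which the magnesium phenoxide delivers formaldehyde only to the single free ortho carbon, a second formaldehyde oxidises the benzylic alkoxide by hydride transfer, and the side-chain alkoxide is simply released again on acidic work-up.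

Step 2
Reactants: 3 acetovanillone [1-(4-hydroxy-3-methoxyphenyl)ethanone]
Product: 4 1-(4-hydroxy-3-iodo-5-methoxyphenyl)ethanone
Conditions: NIS (1.05 equiv), TFA (10 mol %), MeCN, 0 °C → rt
Reagents that add atoms: N-iodosuccinimide, O=C1CCC(=O)N1I
Why: Electrophilic aromatic iodination directed by the free OH to its only open ortho position (para is blocked by the acetyl group), as in the iodination of vanillin.

Step 3
Reactants: 4 1-(4-hydroxy-3-iodo-5-methoxyphenyl)ethanone
Product: 5 1-(3,4-dihydroxy-5-methoxyphenyl)ethanone
Conditions: NaOH (4 M aq., 8 equiv), CuSO4·5H2O (10 mol %), reflux, N2; then HCl to pH 2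
Reagents that add atoms: sodium hydroxide, [Na+].[OH-]
Why: Ullmann-type copper-catalysed hydroxylation of an ortho-iodophenolate (the 5-iodovanillin → 5-hydroxyvanillin transformation), in which the ketone is deactivated towards aldol chemistry as part of the vinylogous phenolate and exclusion of air protects the catecholate.

Step 4
Reactants: 2 2-hydroxy-5-(3-hydroxypropyl)-3-methoxybenzaldehyde; 5 1-(3,4-dihydroxy-5-methoxyphenyl)ethanone
Product: 7 2-(3,4-dihydroxy-5-methoxyphenyl)-6-(3-hydroxypropyl)-8-methoxychromenylium chloride, via 2-hydroxychalcone 6 (not isolated)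
Conditions: dry HCl (4 M in 1,4-dioxane, a little MeOH), 0 °C → rt, dark; Et2O to precipitate
Reagents that add atoms: hydrogen chloride, Cl
Why: Acid-mediated Claisen–Schmidt condensation and pyrylium closure (the classical salicylaldehyde/acetophenone flavylium synthesis, which tolerates free phenols and catechols), in which the enol of 5 attacks protonated 2 to set C3–C4, the ortho-OH of 6 adds 6-exo-trig to the protonated ketone, loss of water gives the aromatic cation that drains the equilibria by precipitation, and the ester-free solvent keeps the primary alcohol unacylated.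

Step 5
Reactants: 7 2-(3,4-dihydroxy-5-methoxyphenyl)-6-(3-hydroxypropyl)-8-methoxychromenylium chloride
Product: 11 Mururin C, via C4-hydroperoxide 8 (not isolated), via cis-epoxy ketone 9 (not isolated), via ketoaldehyde 10 (not isolated)
Conditions: 30 % aq. H2O2 (1.1 equiv), NaOAc/AcOH buffer (pH 5.5), Na2EDTA (1 mol %), t-BuOH–H2O 1:1, 0 °C → rt, N2, dark; then 1 M HCl to pH 2, rt
Reagents that add atoms: hydrogen peroxide, OO
Why: Proposed new method: H2O2 should add reversibly to the unsubstituted C4 of the pyrylium ring to give 8, whose C2=C3 enol ether, made a vinylogous phenol(ate) by the para 4′-OH, displaces water from the O–O bond (Weitz–Scheffer-type closure, 3-exo-tet), and hydration at C2 with opening of O1–C2 then leaves the cis-epoxy ketone 9. The freed ortho-phenol pushes the benzylic epoxide oxygen off old C4 in the manner of an o-quinone methide while the aroyl carbon C2 migrates from old C3 to old C4, so that the C2–C3 bond of the target forms and old C3 leaves the ring as the formyl carbon of 10. The phenol oxygen then closes on the aryl ketone (5-exo-trig) and loss of water aromatises the furan to 11, the brief acidification completing this and returning any unreacted material to water-soluble 7. The closest known reaction types are Weitz–Scheffer epoxidation of chalcones, the acid-induced 1,2-aroyl shift of chalcone epoxides to α-formyl deoxybenzoins, the acid cyclodehydration of o-hydroxyaryl ketoaldehyde equivalents to 2-aryl-3-formylbenzofurans, and peroxide-induced contractions of 3-substituted flavylium salts to 3-acyl-2-arylbenzofurans; what is new is their merger on a 3-unsubstituted, unprotected catechol salt. The stereocentres of 8–10 are racemic and transient and none survives. The step needs the C4 channel to beat Baeyer–Villiger-type cleavage of the C2 hydroperoxide, aroyl to beat hydride migration, and closure on the ketone to beat closure on the aldehyde: the weakly acidic buffer starves the acid-catalysed Criegee path, the open-chain epoxy ketone has the known preference for acyl migration, only closure on the ketone gives a cation stabilised by the 4′-OH ring and the push–pull 4′-O/C2=C3/CHO conjugation, and about one equivalent of metal-free peroxide at pH 5–6 should spare catechol and aldehyde.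

**Compound list**

1 | dihydroconiferyl alcohol, 4-(3-hydroxypropyl)-2-methoxyphenol | COc1cc(CCCO)ccc1O | starting material
2 | 2-hydroxy-5-(3-hydroxypropyl)-3-methoxybenzaldehyde | COc1cc(CCCO)cc(C=O)c1O | intermediate
3 | acetovanillone, 1-(4-hydroxy-3-methoxyphenyl)ethanone | CC(=O)c1ccc(O)c(OC)c1 | starting material
4 | 1-(4-hydroxy-3-iodo-5-methoxyphenyl)ethanone | CC(=O)c1cc(I)c(O)c(OC)c1 | intermediate
5 | 1-(3,4-dihydroxy-5-methoxyphenyl)ethanone | CC(=O)c1cc(O)c(O)c(OC)c1 | intermediate
6 | (E)-1-(3,4-dihydroxy-5-methoxyphenyl)-3-[2-hydroxy-5-(3-hydroxypropyl)-3-methoxyphenyl]prop-2-en-1-one | COc1cc(C(=O)/C=C/c2cc(CCCO)cc(OC)c2O)cc(O)c1O | intermediate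
7 | 2-(3,4-dihydroxy-5-methoxyphenyl)-6-(3-hydroxypropyl)-8-methoxychromenylium chloride (flavylium salt) | COc1cc(-c2ccc3cc(CCCO)cc(OC)c3[o+]2)cc(O)c1O.[Cl-] | intermediate
8 | 5-[4-hydroperoxy-6-(3-hydroxypropyl)-8-methoxy-4H-chromen-2-yl]-3-methoxybenzene-1,2-diol (racemic at C4) | COc1cc(C2=CC(OO)c3cc(CCCO)cc(OC)c3O2)cc(O)c1O | intermediate
9 | (3,4-dihydroxy-5-methoxyphenyl){cis-3-[2-hydroxy-5-(3-hydroxypropyl)-3-methoxyphenyl]oxiran-2-yl}methanone (racemic, one enantiomer drawn) | COc1cc(C(=O)[C@H]2O[C@H]2c2cc(CCCO)cc(OC)c2O)cc(O)c1O | intermediate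
10 | 3-(3,4-dihydroxy-5-methoxyphenyl)-2-[2-hydroxy-5-(3-hydroxypropyl)-3-methoxyphenyl]-3-oxopropanal (enolisable, configurationally labile) | COc1cc(C(=O)C(C=O)c2cc(CCCO)cc(OC)c2O)cc(O)c1O | intermediate
11 | Mururin C, 2-(3,4-dihydroxy-5-methoxyphenyl)-5-(3-hydroxypropyl)-7-methoxy-1-benzofuran-3-carbaldehyde | COc1cc(-c2oc3c(OC)cc(CCCO)cc3c2C=O)cc(O)c1O | target

**Summary**

Total step count: 5
Longest linear sequence: 4 (3 → 4 → 5 → 7 → 11)

**Steps most likely to fail**

**1. Step 5 (Proposed new method).**
- Peroxide capture at C2 could lead to Baeyer–Villiger-type scission of C2–C3.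
- Hydride could migrate instead of the aroyl group.
- Solvent could trap the quinone-methide-like stage.
- The catechol or the new aldehyde could be over-oxidised.

The fallback uses only known chemistry, sets out from 2 and 5, and returns at 11.
- MOMCl/i-Pr2NEt would convert 2 into 3-methoxy-2-(methoxymethoxy)-5-[3-(methoxymethoxy)propyl]benzaldehyde F1.
- The same reagents would convert 5 into 1-[3-methoxy-4,5-bis(methoxymethoxy)phenyl]ethanone F2.
- Base-mediated Claisen–Schmidt condensation (KOH, EtOH) would give the tetra-MOM (E)-chalcone F3.
- Weitz–Scheffer epoxidation (H2O2, NaOH, MeOH–THF, 0 °C) would give the trans-epoxy ketone F4.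
- BF3·OEt2 in CH2Cl2 at −20 °C would trigger the established 1,2-aroyl shift to the protected α-formyl deoxybenzoin F5.
- Aqueous HCl in MeOH–THF (or p-TsOH in (CF3)2CHOH) would strip the four MOM groups and cyclodehydrate to 11.

**2. Step 4.**
- Enolisation of the p-hydroxyaryl ketone could be sluggish.
- The salt could fail to precipitate, so the equilibria would not be drained.
- Acid could induce substitution or etherification at the primary alcohol.

The fallback separates C–C bond formation from ring closure, sets out from 5 (with 2), and returns at 7.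
- 2,2-Dimethoxypropane/p-TsOH would mask 5 as 1-(7-methoxy-2,2-dimethyl-1,3-benzodioxol-5-yl)ethanone F6.
- Its enolate (KOH, EtOH) would condense with the phenolate of 2 to the isolable acetonide-protected (E)-2-hydroxychalcone F7.
- Warm methanolic HCl would then unmask the catechol and close the pyrylium ring in a separate operation to give 7.

**3. Step 1.**
- The formylation could stall through chelation of magnesium by the guaiacyl O,O-pair or by the side-chain alkoxide.
- The reaction could be held up at the benzylic alcohol stage.

The fallback sets out from 1 and returns at 2.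
- Lederer–Manasse hydroxymethylation (37 % aq. CH2O, NaOH, rt) at the only free ortho position would give 2-(hydroxymethyl)-4-(3-hydroxypropyl)-6-methoxyphenol F8.
- Activated MnO2 (EtOAc, rt) would oxidise only the benzylic alcohol, giving 2.

**Further compounds**

F1 | step 5 | 3-methoxy-2-(methoxymethoxy)-5-[3-(methoxymethoxy)propyl]benzaldehyde | COCOCCCc1cc(C=O)c(OCOC)c(OC)c1
F2 | step 5 | 1-[3-methoxy-4,5-bis(methoxymethoxy)phenyl]ethanone | CC(=O)c1cc(OC)c(OCOC)c(OCOC)c1
F3 | step 5 | (E)-1-[3-methoxy-4,5-bis(methoxymethoxy)phenyl]-3-{3-methoxy-2-(methoxymethoxy)-5-[3-(methoxymethoxy)propyl]phenyl}prop-2-en-1-one | COCOCCCc1cc(/C=C/C(=O)c2cc(OC)c(OCOC)c(OCOC)c2)c(OCOC)c(OC)c1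
F4 | step 5 | trans-epoxy ketone of F3 (racemic, one enantiomer drawn) | COCOCCCc1cc([C@H]2O[C@@H]2C(=O)c2cc(OC)c(OCOC)c(OCOC)c2)c(OCOC)c(OC)c1
F5 | step 5 | 3-[3-methoxy-4,5-bis(methoxymethoxy)phenyl]-2-{3-methoxy-2-(methoxymethoxy)-5-[3-(methoxymethoxy)propyl]phenyl}-3-oxopropanal | COCOCCCc1cc(C(C=O)C(=O)c2cc(OC)c(OCOC)c(OCOC)c2)c(OCOC)c(OC)c1
F6 | step 4 | 1-(7-methoxy-2,2-dimethyl-1,3-benzodioxol-5-yl)ethanone | CC(=O)c1cc(OC)c2OC(C)(C)Oc2c1
F7 | step 4 | (E)-3-[2-hydroxy-5-(3-hydroxypropyl)-3-methoxyphenyl]-1-(7-methoxy-2,2-dimethyl-1,3-benzodioxol-5-yl)prop-2-en-1-one | COc1cc(CCCO)cc(/C=C/C(=O)c2cc(OC)c3OC(C)(C)Oc3c2)c1O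
F8 | step 1 | 2-(hydroxymethyl)-4-(3-hydroxypropyl)-6-methoxyphenol | COc1cc(CCCO)cc(CO)c1O
A1 | direct plan | 4-[3-(benzyloxy)propyl]-2-iodo-6-methoxyphenol | COc1cc(CCCOCc2ccccc2)cc(I)c1O
A2 | direct plan | {[3,4-bis(benzyloxy)-5-methoxyphenyl]ethynyl}trimethylsilane | COc1cc(C#C[Si](C)(C)C)cc(OCc2ccccc2)c1OCc1ccccc1
A3 | direct plan | 2-[3,4-bis(benzyloxy)-5-methoxyphenyl]-5-[3-(benzyloxy)propyl]-7-methoxy-1-benzofuran | COc1cc(-c2cc3cc(CCCOCc4ccccc4)cc(OC)c3o2)cc(OCc2ccccc2)c1OCc1ccccc1
A4 | direct plan | 2-[3,4-bis(benzyloxy)-5-methoxyphenyl]-5-[3-(benzyloxy)propyl]-7-methoxy-1-benzofuran-3-carbaldehyde | COc1cc(-c2oc3c(OC)cc(CCCOCc4ccccc4)cc3c2C=O)cc(OCc2ccccc2)c1OCc1ccccc1
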